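**Retrosynthetic overview**
1. Target 12 comes from dihydroxy lactone 11 by methylation of the free, non-chelated C6 phenol.
2. Lactone 11 comes from resorcinol mesylate 9 and CO2: the carboxyl unit (C1 with both its oxygens) is inserted in one operation, C8a–C1 by Kolbe–Schmitt carboxylation and O2–C3 by SN2 lactonisation with inversion.
3. Enabling feature: in ring A, C8a is ortho to the C8 oxygen and para to the C6 oxygen (resorcinol pattern), so it is the carbon nucleophile for CO2. C3 lies five atoms from the new carboxylate oxygen (6-exo-tet) but is out of reach of both phenol oxygens (meta), and the 5-alkylresorcinol is mirror-symmetric, so both ring carbons flanking the side chain are the same.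
4. Mesylate 9 comes from cross-metathesis of alkenyl mesylate 6 with hept-1-en-3-one 7, then one hydrogenation that saturates the C=C and removes both benzyl ethers.
5. Mesylate 6 comes from copper-catalysed opening of (S)-1,2-epoxy-7-octene 2 (hydrolytic kinetic resolution) by an aryl Grignard reagent. Ring A is bought; ring B (the lactone) is the only ring formed, in step 6.

Key step: step 6

Remark: the target is read as (3R)-8-hydroxy-6-methoxy-3-(7-oxoundecyl)-3,4-dihydroisocoumarin; racemic 1,2-epoxy-7-octene, 1,3-bis(benzyloxy)-5-bromobenzene and hept-1-en-3-one are taken as purchasable.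

**Route**

Step 1
Reactants: 1 rac-2-(hex-5-en-1-yl)oxirane (racemic 1,2-epoxy-7-octene)
Product: 2 (S)-2-(hex-5-en-1-yl)oxirane
Conditions: (S,S)-(salen)Co(OAc) (trivalent cobalt; salen = N,N′-bis(3,5-di-tert-butylsalicylidene)-1,2-cyclohexanediaminate; 0.5 mol %), H2O (0.55 equiv), THF, 0 °C → rt; distillation
Reagents that add atoms: none
Why: Hydrolytic kinetic resolution (Jacobsen) should hydrolyse the (R)-epoxide selectively and leave the (S)-epoxide, which supplies the one stereocentre that is later inverted to (R)-C3.

Step 2
Reactants: 2 (S)-2-(hex-5-en-1-yl)oxirane; 3 1,3-bis(benzyloxy)-5-bromobenzene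
Product: 5 (S)-1-[3,5-bis(benzyloxy)phenyl]oct-7-en-2-ol, via aryl Grignard reagent 4 (not isolated)
Conditions: 3, Mg, THF, reflux; then CuI (copper monoiodide, 10 mol %), 2, THF, −40 → 0 °C; 1 M HCl work-up
Reagents that add atoms: none
Why: Grignard formation followed by copper-catalysed SN2 opening of the terminal epoxide at its unsubstituted carbon should leave the stereocentre untouched, so the (S)-epoxide gives the (S)-alcohol.

Step 3
Reactants: 5 (S)-1-[3,5-bis(benzyloxy)phenyl]oct-7-en-2-ol
Product: 6 (S)-1-[3,5-bis(benzyloxy)phenyl]oct-7-en-2-yl methanesulfonate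
Conditions: MsCl, Et3N, CH2Cl2, 0 °C
Reagents that add atoms: methanesulfonyl chloride, CS(=O)(=O)Cl
Why: O-Sulfonylation of a secondary alcohol proceeds with retention at carbon and is done before metathesis so that no free hydroxyl can add (oxa-Michael) to the enone made next.

Step 4
Reactants: 6 (S)-1-[3,5-bis(benzyloxy)phenyl]oct-7-en-2-yl methanesulfonate; 7 hept-1-en-3-one
Product: 8 (2S,7E)-1-[3,5-bis(benzyloxy)phenyl]-9-oxotridec-7-en-2-yl methanesulfonate
Conditions: second-generation Hoveyda–Grubbs catalyst RuCl2(H2IMes)(=CH–C6H4-2-OiPr) (3 mol %), 7 (3 equiv), CH2Cl2, 40 °C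
Reagents that add atoms: none
Why: Olefin cross-metathesis between a terminal alkene and an electron-poor vinyl ketone is selective for the cross product, and the alkene geometry is irrelevant because the double bond is hydrogenated next.

Step 5
Reactants: 8 (2S,7E)-1-[3,5-bis(benzyloxy)phenyl]-9-oxotridec-7-en-2-yl methanesulfonate
Product: 9 (S)-1-(3,5-dihydroxyphenyl)-9-oxotridecan-2-yl methanesulfonate
Conditions: H2 (1 atm), 10% Pd/C, EtOAc, rt
Reagents that add atoms: none
Why: Heterogeneous catalytic hydrogenation should saturate the enone C=C and hydrogenolyse both aryl benzyl ethers, while the dialkyl ketone and the non-benzylic secondary mesylate are inert under neutral conditions.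

Step 6
Reactants: 9 (S)-1-(3,5-dihydroxyphenyl)-9-oxotridecan-2-yl methanesulfonate
Product: 11 (R)-6,8-dihydroxy-3-(7-oxoundecyl)isochroman-1-one, via resorcylate salt 10 (not isolated)
Conditions: DBU (2.5 equiv), CO2 (1 atm), MeCN (0.02 M), 30 °C, then 60 °C; 1 M HCl work-up
Reagents that add atoms: carbon dioxide, O=C=O
Why: Proposed new method: DBU under CO2 should carboxylate the resorcinol at a ring carbon ortho to one oxygen and para to the other (Kolbe–Schmitt pathway through the dienone carboxylate, rearomatising to the hydrogen-bonded 2,4-dihydroxybenzoate 10), and the carboxylate oxygen should then displace the secondary mesylate in the same flask; the closest known reaction types are the organic-base-mediated Kolbe–Schmitt carboxylation of resorcinols at atmospheric CO2 pressure and the SN2 lactonisation of carboxylate salts onto secondary sulfonates, not yet merged into one CO2-inserting operation on this substrate class. Ring B (the six-membered lactone) closes by 6-exo-tet attack of the carboxylate oxygen on C3. The C3 stereocentre is set as (R) by inversion of the (S)-mesylate, so it is controlled by the existing centre and the SN2 mechanism. Regioselectivity is needed between the carbon flanked by the two hydroxyls and the two carbons flanking the side chain: the latter two are identical by the mirror symmetry of the 5-alkylresorcinol, and carboxylation between the hydroxyls is reversible and cannot lactonise, so it should drain back through the irreversible ring closure. Chemoselectivity (carboxylate over phenoxide alkylation, substitution over elimination) rests on the meta placement of both phenol oxygens relative to the side chain, which allows no small-ring O- or C-alkylation, on high dilution, and on the CO2 atmosphere that keeps DBU buffered as its salts. The unprotected ketone should be tolerated because any α-carboxylation is reversible and is lost on acidic work-up.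

Step 7
Reactants: 11 (R)-6,8-dihydroxy-3-(7-oxoundecyl)isochroman-1-one
Product: 12 (R)-8-hydroxy-6-methoxy-3-(7-oxoundecyl)isochroman-1-one
Conditions: MeI (1.1 equiv), K2CO3 (1.2 equiv), acetone, rt
Reagents that add atoms: iodomethane, CI
Why: Williamson O-methylation should occur only at the C6 phenol, because the C8 phenol is hydrogen-bonded to the lactone carbonyl and is much less acidic and nucleophilic.

**Compound list**
1 | rac-2-(hex-5-en-1-yl)oxirane | C=CCCCCC1CO1 | starting material
2 | (S)-2-(hex-5-en-1-yl)oxirane | C=CCCCC[C@H]1CO1 | intermediate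
3 | 1,3-bis(benzyloxy)-5-bromobenzene | Brc1cc(OCc2ccccc2)cc(OCc2ccccc2)c1 | starting material
4 | [3,5-bis(benzyloxy)phenyl]magnesium bromide | Br[Mg]c1cc(OCc2ccccc2)cc(OCc2ccccc2)c1 | intermediate (not isolated)
5 | (S)-1-[3,5-bis(benzyloxy)phenyl]oct-7-en-2-ol | C=CCCCC[C@@H](Cc1cc(OCc2ccccc2)cc(OCc2ccccc2)c1)O | intermediate
6 | (S)-1-[3,5-bis(benzyloxy)phenyl]oct-7-en-2-yl methanesulfonate | C=CCCCC[C@@H](Cc1cc(OCc2ccccc2)cc(OCc2ccccc2)c1)OS(C)(=O)=O | intermediate
7 | hept-1-en-3-one | CCCCC(=O)C=C | starting material
8 | (2S,7E)-1-[3,5-bis(benzyloxy)phenyl]-9-oxotridec-7-en-2-yl methanesulfonate | CCCCC(=O)/C=C/CCCC[C@@H](Cc1cc(OCc2ccccc2)cc(OCc2ccccc2)c1)OS(C)(=O)=O | intermediate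
9 | (S)-1-(3,5-dihydroxyphenyl)-9-oxotridecan-2-yl methanesulfonate | CCCCC(=O)CCCCCC[C@@H](Cc1cc(O)cc(O)c1)OS(C)(=O)=O | intermediate
10 | DBU-H+ 2,4-dihydroxy-6-[(2S)-2-(methanesulfonyloxy)-9-oxotridecyl]benzoate | CCCCC(=O)CCCCCC[C@@H](Cc1cc(O)cc(O)c1C(=O)[O-])OS(C)(=O)=O.C1CCC2=[NH+]CCCN2CC1 | intermediate (not isolated)
11 | (R)-6,8-dihydroxy-3-(7-oxoundecyl)isochroman-1-one | CCCCC(=O)CCCCCC[C@@H]1Cc2cc(O)cc(O)c2C(=O)O1 | intermediate
12 | (R)-8-hydroxy-6-methoxy-3-(7-oxoundecyl)isochroman-1-one | CCCCC(=O)CCCCCC[C@@H]1Cc2cc(OC)cc(O)c2C(=O)O1 | target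

**Step count**
Total steps: 7. Longest linear sequence: 7 steps (1 → 12).

**Steps most likely to fail**

1. Step 6 (proposed new method). Base-induced elimination of the mesylate to the styrene, or intermolecular O-alkylation, may outrun carboxylation; alternatively the carboxylation may stall at a salt that does not close. The fallback uses known chemistry and brings the carboxyl carbon in at the aldehyde level. From 9, Vilsmeier–Haack formylation (POCl3, DMF, 0 °C → rt, then aq. NaOAc) at a ring carbon flanking the side chain should give (S)-1-(2-formyl-3,5-dihydroxyphenyl)-9-oxotridecan-2-yl methanesulfonate F1. Chlorite (Lindgren–Pinnick) oxidation (NaClO2, NaH2PO4, sulfamic acid, aq. dioxane) should give 2,4-dihydroxy-6-[(2S)-2-(methanesulfonyloxy)-9-oxotridecyl]benzoic acid F2. Cs2CO3 in DMF (40 °C, dilute) should then close the lactone by SN2 with inversion, returning to the route at 11.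

2. Step 5. The sulfonate may be lost on the catalyst (solvolysis or elimination), or hydrogenolysis of the aryl benzyl ethers may be incomplete. The fallback separates the two tasks and avoids hydrogenolysis. From 8, homogeneous hydrogenation (H2, RhCl(PPh3)3, benzene/EtOH) should saturate only the C=C and give (S)-1-[3,5-bis(benzyloxy)phenyl]-9-oxotridecan-2-yl methanesulfonate F3. Lewis-acid debenzylation (BCl3, pentamethylbenzene, CH2Cl2, −78 °C) should then give 9, where the route is rejoined.

3. Step 7. Site selectivity may be lost, with methylation of both phenols. The fallback replaces selective methylation by selective demethylation. From 11, exhaustive methylation (excess MeI, K2CO3, DMF, 50 °C) should give (R)-6,8-dimethoxy-3-(7-oxoundecyl)isochroman-1-one F4. Chelation-directed cleavage of the methyl ether next to the lactone carbonyl (BCl3, CH2Cl2, −78 → 0 °C) should give 12 directly.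

**Further compounds**
F1 | step 6 | (S)-1-(2-formyl-3,5-dihydroxyphenyl)-9-oxotridecan-2-yl methanesulfonate | CCCCC(=O)CCCCCC[C@@H](Cc1cc(O)cc(O)c1C=O)OS(C)(=O)=O
F2 | step 6 | 2,4-dihydroxy-6-[(2S)-2-(methanesulfonyloxy)-9-oxotridecyl]benzoic acid | CCCCC(=O)CCCCCC[C@@H](Cc1cc(O)cc(O)c1C(=O)O)OS(C)(=O)=O
F3 | step 5 | (S)-1-[3,5-bis(benzyloxy)phenyl]-9-oxotridecan-2-yl methanesulfonate | CCCCC(=O)CCCCCC[C@@H](Cc1cc(OCc2ccccc2)cc(OCc2ccccc2)c1)OS(C)(=O)=O
F4 | step 7 | (R)-6,8-dimethoxy-3-(7-oxoundecyl)isochroman-1-one | CCCCC(=O)CCCCCC[C@@H]1Cc2cc(OC)cc(OC)c2C(=O)O1
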